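The route rests on cutting the bond between the trioxygenated arene (ring A) and C2 of the tetrahydropyran (ring B). C2 carries O1 and lies β to the C4 oxygen. At the enone level O1–C2=C3–C4=O, both heteroatom groups therefore steer an aryl–palladium species to C2. A Mizoroki–Heck reaction couples an aryl iodide with the C2–H bond of an enantioenriched 2,3-dihydro-4H-pyran-4-one, itself made in one catalytic hetero-Diels–Alder step. This joins the two halves without prior activation of the heterocycle. C2 stays trigonal, and the lone C6 stereocentre then relays the all-equatorial array: hydrogenation sets C2, axial hydride attack sets C4.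

Key step: step 5

Remark on numbering: in all explanations ring B keeps the numbering of the target (O1, C2 aryl-bearing, C3, C4, C5, C6 side-chain-bearing); compound names follow systematic numbering.
Assumption: the Ti(OiPr)4/(R)-BINOL catalyst is taken to expose the Re face of aldehyde 3, as in related additions to unbranched aldehydes; should the sense prove opposite, (S)-BINOL is used.

Step 1
Reactants: 1 1-(benzyloxy)-4-iodobenzene; 2 allyl alcohol (prop-2-en-1-ol)
Product: 3 3-[4-(benzyloxy)phenyl]propanal
Conditions: Pd(OAc)2 (2 mol %), n-Bu4NCl, NaHCO3, DMF, 40 °C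
Reagents that add atoms: none
Why: Phosphine-free Mizoroki–Heck arylation of allyl alcohol, in which β-hydride elimination toward the carbinol carbon should deliver the saturated aldehyde directly and no stereocentre is formed.

Step 2
Reactants: 3 3-[4-(benzyloxy)phenyl]propanal; 4 Danishefsky's diene, (E)-1-methoxy-3-(trimethylsilyloxy)buta-1,3-diene
Product: 6 (2S)-2-{2-[4-(benzyloxy)phenyl]ethyl}-2,3-dihydro-4H-pyran-4-one, via silyl aldol adduct 5 (not isolated)
Conditions: Ti(OiPr)4 (10 mol %), (R)-BINOL (20 mol %), 4 Å MS, Et2O, −20 °C; then CF3CO2H, CH2Cl2, 0 °C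
Reagents that add atoms: none
Why: Titanium–BINOL-catalysed formal hetero-Diels–Alder reaction (Mukaiyama aldol addition, then acid-induced ring closure with loss of methanol), in which the chiral titanium complex shields the Si face of the aldehyde so that attack on the Re face sets C6 as S.

Step 3
Reactants: 7 2-hydroxy-5-iodo-3-methoxybenzaldehyde
Product: 9 5-iodo-3-methoxybenzene-1,2-diol, via aryl formate 8 (not isolated)
Conditions: H2O2 (30 % aq), NaOH, H2O–THF, 0 °C to rt, Ar; then HCl
Reagents that add atoms: hydrogen peroxide OO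
Why: Dakin oxidation, in which hydroperoxide adds to the ortho-hydroxy aldehyde, the electron-rich aryl group migrates to oxygen and the formate is hydrolysed in situ, while the aryl iodide is inert.

Step 4
Reactants: 9 5-iodo-3-methoxybenzene-1,2-diol
Product: 10 1,2-bis(benzyloxy)-5-iodo-3-methoxybenzene
Conditions: BnBr, K2CO3, DMF, rt to 50 °C, Ar
Reagents that add atoms: benzyl bromide BrCc1ccccc1
Why: Williamson etherification of both phenols masks the oxidation-prone catechol with groups that survive the palladium coupling and fall in the later hydrogenation.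

Step 5
Reactants: 6 (2S)-2-{2-[4-(benzyloxy)phenyl]ethyl}-2,3-dihydro-4H-pyran-4-one; 10 1,2-bis(benzyloxy)-5-iodo-3-methoxybenzene
Product: 11 (2S)-6-[3,4-bis(benzyloxy)-5-methoxyphenyl]-2-{2-[4-(benzyloxy)phenyl]ethyl}-2,3-dihydro-4H-pyran-4-one
Conditions: Pd(OAc)2 (10 mol %), PPh3 (20 mol %), Ag2CO3 (1.0 equiv), MeCN, 70 °C
Reagents that add atoms: none
Why: Oxidative addition of 10 to zerovalent palladium and abstraction of iodide by Ag2CO3 should give a cationic aryl–palladium species that adds syn across C2=C3 of 6, aryl to C2 and palladium to C3, where the metal is held as an oxa-π-allyl (palladium enolate). Through this enolate the metal can change ring face, so that syn β-hydride elimination of the C2–H restores the enone and carbonate takes up the acid and returns zerovalent palladium. The closest known reaction type is the Mizoroki–Heck vinylic substitution of cyclic enones and of glycal-type cyclic enol ethers with aryl iodides. No ring is closed and no stereocentre is formed: C2 is left trigonal on purpose, and the C6 stereocentre lies outside the reacting π system and should be untouched by the weak base. The step needs regioselectivity for C2 over C3, which the substrate secures because the O1 lone pair and the C4 carbonyl polarise the alkene in the same sense. It also needs vinylic substitution instead of hydroarylation, which the aprotic medium free of amine or formate hydride donors favours, since protonolysis of the enolate would strand divalent palladium and end turnover, while the benzyl and methyl ethers are inert.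

Step 6
Reactants: 11 (2S)-6-[3,4-bis(benzyloxy)-5-methoxyphenyl]-2-{2-[4-(benzyloxy)phenyl]ethyl}-2,3-dihydro-4H-pyran-4-one
Product: 12 (2S,6S)-2-(3,4-dihydroxy-5-methoxyphenyl)-6-[2-(4-hydroxyphenyl)ethyl]oxan-4-one (2,6-cis)
Conditions: H2 (1 atm), 10 % Pd/C, EtOAc–MeOH, rt
Reagents that add atoms: none
Why: Heterogeneous catalytic hydrogenation should add hydrogen syn to C2=C3 from the ring face opposite the C6 side chain, which places the aryl group cis to that chain (also the more stable diequatorial isomer, 2S), and the same catalyst hydrogenolyses the three aryl benzyl ethers.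

Step 7
Reactants: 12 (2S,6S)-2-(3,4-dihydroxy-5-methoxyphenyl)-6-[2-(4-hydroxyphenyl)ethyl]oxan-4-one
Product: 13 (2S,4R,6S)-2-(3,4-dihydroxy-5-methoxyphenyl)-6-[2-(4-hydroxyphenyl)ethyl]oxan-4-ol (all-cis, target)
Conditions: NaBH4, MeOH–THF, −40 °C, Ar; then aq NH4Cl
Reagents that add atoms: none
Why: Borohydride reduction of a conformationally locked chair ketone, in which the small hydride attacks C4 along the axial trajectory so that the new hydroxyl ends equatorial and cis to the C2 and C6 substituents (4R).

Compound list
1 | 1-(benzyloxy)-4-iodobenzene | Ic1ccc(OCc2ccccc2)cc1 | starting material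
2 | allyl alcohol (prop-2-en-1-ol) | C=CCO | starting material
3 | 3-[4-(benzyloxy)phenyl]propanal | O=CCCc1ccc(OCc2ccccc2)cc1 | intermediate
4 | Danishefsky's diene, (E)-1-methoxy-3-(trimethylsilyloxy)buta-1,3-diene | CO/C=C/C(=C)O[Si](C)(C)C | starting material
5 | (1E,5S)-7-[4-(benzyloxy)phenyl]-1-methoxy-5-(trimethylsilyloxy)hept-1-en-3-one (silyl aldol adduct) | CO/C=C/C(=O)C[C@H](CCc1ccc(OCc2ccccc2)cc1)O[Si](C)(C)C | intermediate
6 | (2S)-2-{2-[4-(benzyloxy)phenyl]ethyl}-2,3-dihydro-4H-pyran-4-one | O=C1C[C@H](CCc2ccc(OCc3ccccc3)cc2)OC=C1 | intermediate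
7 | 2-hydroxy-5-iodo-3-methoxybenzaldehyde | COc1cc(I)cc(C=O)c1O | starting material
8 | 2-hydroxy-5-iodo-3-methoxyphenyl formate (aryl formate) | COc1cc(I)cc(OC=O)c1O | intermediate
9 | 5-iodo-3-methoxybenzene-1,2-diol | COc1cc(I)cc(O)c1O | intermediate
10 | 1,2-bis(benzyloxy)-5-iodo-3-methoxybenzene | COc1cc(I)cc(OCc2ccccc2)c1OCc1ccccc1 | intermediate
11 | (2S)-6-[3,4-bis(benzyloxy)-5-methoxyphenyl]-2-{2-[4-(benzyloxy)phenyl]ethyl}-2,3-dihydro-4H-pyran-4-one | COc1cc(C2=CC(=O)C[C@H](CCc3ccc(OCc4ccccc4)cc3)O2)cc(OCc2ccccc2)c1OCc1ccccc1 | intermediate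
12 | (2S,6S)-2-(3,4-dihydroxy-5-methoxyphenyl)-6-[2-(4-hydroxyphenyl)ethyl]oxan-4-one | COc1cc([C@@H]2CC(=O)C[C@H](CCc3ccc(O)cc3)O2)cc(O)c1O | intermediate
13 | (2S,4R,6S)-2-(3,4-dihydroxy-5-methoxyphenyl)-6-[2-(4-hydroxyphenyl)ethyl]oxan-4-ol | COc1cc([C@@H]2C[C@H](O)C[C@H](CCc3ccc(O)cc3)O2)cc(O)c1O | target

Total step count: 7
Longest linear sequence: 5 steps (steps 1, 2, 5, 6, 7; the arene branch, steps 3, 4, 5, 6, 7, is equally long)

Steps most likely to fail

**Step 5.** Insertion into the push–pull alkene may be slow. Aryl homocoupling, protonolysis of the palladium enolate (hydroarylation, which halts turnover) and precipitation of palladium metal could then compete. The fallback is an arylative carbonyl transposition of the Stork–Danheiser type that sets out from 3 and 10 and comes back at 11.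
- Aldehyde 3 and Brassard's diene, 1,3-dimethoxy-1-(trimethylsilyloxy)buta-1,3-diene, should combine under Ti(OiPr)4/(R)-BINOL catalysis in a hetero-Diels–Alder reaction. The product is the vinylogous carbonate (6S)-6-{2-[4-(benzyloxy)phenyl]ethyl}-4-methoxy-5,6-dihydro-2H-pyran-2-one F1.
- Iodine–lithium exchange on 10 (n-BuLi, THF, −78 °C) gives [3,4-bis(benzyloxy)-5-methoxyphenyl]lithium F2.
- This aryllithium should add 1,2 to the lactone carbonyl of F1 to give the cyclic hemiketal (6S)-2-[3,4-bis(benzyloxy)-5-methoxyphenyl]-6-{2-[4-(benzyloxy)phenyl]ethyl}-4-methoxy-5,6-dihydro-2H-pyran-2-ol F3.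
- Dilute HCl in THF ionises the hemiketal, water enters at C4 and methanol leaves. This gives 11 with the aryl group on the former lactone carbon.

**Step 6.** The aryl benzyl ethers should fall first. The remaining alkene, then conjugated with both a free para-hydroxyphenyl group and the ketone, may resist saturation. Forcing conditions would invite hydrogenolysis of the benzylic C2–O1 bond, and facial selectivity may be poor. The fallback reverses the order of the two reductions, sets out from 11 and comes back at 13.
- Luche reduction (NaBH4, CeCl3·7H2O, MeOH, −78 °C) should give the pseudo-equatorial allylic alcohol (2S,4R)-6-[3,4-bis(benzyloxy)-5-methoxyphenyl]-2-{2-[4-(benzyloxy)phenyl]ethyl}-3,4-dihydro-2H-pyran-4-ol F4. Its aryl enol ether is no longer deactivated by a carbonyl group.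
- Hydrogenation over Pd/C (EtOAc, solid NaHCO3) from the face opposite both substituents, with loss of the three benzyl groups, should lead directly to 13. This follows the known behaviour of C-aryl glycals.

**Step 7.** Under the basic borohydride conditions the phenoxide-rich ketone may open by retro-oxa-Michael reaction. The catecholate may also oxidise in air, and borate complexation may hamper isolation. The fallback keeps the phenols masked until the end, sets out from 11 and comes back at 13.
- Hydrogenation over Pd/C poisoned with Ph2S should saturate only the alkene. The product is (2S,6S)-2-[3,4-bis(benzyloxy)-5-methoxyphenyl]-6-{2-[4-(benzyloxy)phenyl]ethyl}oxan-4-one F5.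
- NaBH4 in MeOH–THF should then give (2S,4R,6S)-2-[3,4-bis(benzyloxy)-5-methoxyphenyl]-6-{2-[4-(benzyloxy)phenyl]ethyl}oxan-4-ol F6 by axial attack.
- Neutral hydrogenolysis (H2, Pd/C, EtOAc–MeOH) releases 13 as the last operation.

Further compounds
F1 | step 5 | (6S)-6-{2-[4-(benzyloxy)phenyl]ethyl}-4-methoxy-5,6-dihydro-2H-pyran-2-one | O=C1C=C(OC)C[C@H](CCc2ccc(OCc3ccccc3)cc2)O1
F2 | step 5 | [3,4-bis(benzyloxy)-5-methoxyphenyl]lithium | [Li]c1cc(OC)c(OCc2ccccc2)c(OCc2ccccc2)c1
F3 | step 5 | (6S)-2-[3,4-bis(benzyloxy)-5-methoxyphenyl]-6-{2-[4-(benzyloxy)phenyl]ethyl}-4-methoxy-5,6-dihydro-2H-pyran-2-ol | OC1(c2cc(OC)c(OCc3ccccc3)c(OCc3ccccc3)c2)C=C(OC)C[C@H](CCc2ccc(OCc3ccccc3)cc2)O1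
F4 | step 6 | (2S,4R)-6-[3,4-bis(benzyloxy)-5-methoxyphenyl]-2-{2-[4-(benzyloxy)phenyl]ethyl}-3,4-dihydro-2H-pyran-4-ol | COc1cc(C2=C[C@H](O)C[C@H](CCc3ccc(OCc4ccccc4)cc3)O2)cc(OCc2ccccc2)c1OCc1ccccc1
F5 | step 7 | (2S,6S)-2-[3,4-bis(benzyloxy)-5-methoxyphenyl]-6-{2-[4-(benzyloxy)phenyl]ethyl}oxan-4-one | COc1cc([C@@H]2CC(=O)C[C@H](CCc3ccc(OCc4ccccc4)cc3)O2)cc(OCc2ccccc2)c1OCc1ccccc1
F6 | step 7 | (2S,4R,6S)-2-[3,4-bis(benzyloxy)-5-methoxyphenyl]-6-{2-[4-(benzyloxy)phenyl]ethyl}oxan-4-ol | COc1cc([C@@H]2C[C@H](O)C[C@H](CCc3ccc(OCc4ccccc4)cc3)O2)cc(OCc2ccccc2)c1OCc1ccccc1
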